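**Retrosynthetic overview**

1. Numbering follows the chroman-4-one (ring A = benzene ring, ring B = pyranone ring). The plan rests on one feature: carbonyl carbon C4 is bonded to aryl carbon C4a, which is ortho to O1, and O1–C2(quaternary, S)–C3–C4 maps onto the O–C–C≡C unit of an aryl ether of a tertiary propargylic alcohol.
2. Target ⇒ (desilylation, oxidation at C4, Markovnikov hydration of C3=C4) 2H-chromene ⇒ (C4–C4a, gold-catalysed 6-endo hydroarylation) terminal aryl propargyl ether. Ring A is bought, and ring B is the only ring formed.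
3. Aryl propargyl ether ⇒ (O1–C8a, SNAr with retention at C2) (S)-dehydrolinalool + 2-bromo-4-fluorobenzaldehyde. The formyl group activates the fluoride and then becomes the C6 oxygen by Baeyer–Villiger oxidation. The same peracid/hydride pair turns the chain alkene into the tertiary carbinol before gold meets the alkyne.
4. (S)-Dehydrolinalool ⇒ geraniol by Sharpless epoxidation (sets C2), Appel chlorination and base-induced double elimination.

Key step: step 9

Remark: the chain epoxide carbon formed in step 5 and carbinol carbon C4 formed in step 10 arise as epimer mixtures. Steps 6 and 11 erase these centres, so they are drawn undefined.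

**Route**

Step 1
Reactants: 1 geraniol
Product: 2 (2S,3S)-2,3-epoxygeraniol
Conditions: Ti(OiPr)4 (5 mol %), L-(+)-DET (6 mol %), t-BuOOH, 4 Å MS, CH2Cl2, −20 °C
Reagents that add atoms: tert-butyl hydroperoxide CC(C)(C)OO
Why: Katsuki–Sharpless asymmetric epoxidation, in which the titanium tartrate complex binds the allylic alcohol, so only the C2=C3 alkene reacts and L-(+)-DET directs oxygen to the face that makes the methyl-bearing carbon (the future C2 of ring B) S.

Step 2
Reactants: 2 (2S,3S)-2,3-epoxygeraniol
Product: 3 (2R,3S)-1-chloro-2,3-epoxy-3,7-dimethyloct-6-ene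
Conditions: PPh3, CCl4, reflux
Reagents that add atoms: carbon tetrachloride ClC(Cl)(Cl)Cl
Why: Appel reaction, a neutral SN2 chlorination of the primary alcohol that leaves the epoxide, its two stereocentres and the remote alkene alone (the descriptor of the CH carbon changes to R only through the CIP ranking of CH2Cl).

Step 3
Reactants: 3 (2R,3S)-1-chloro-2,3-epoxy-3,7-dimethyloct-6-ene
Product: 5 (S)-3,7-dimethyloct-6-en-1-yn-3-ol ((S)-dehydrolinalool), via chlorovinyl alkoxide 4 (not isolated)
Conditions: n-BuLi (3.3 equiv), THF, −78 → −30 °C; then H2O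
Reagents that add atoms: none
Why: Base-induced double elimination of a 2,3-epoxy chloride, in which deprotonation at CH2Cl opens the epoxide to 4, a second equivalent removes HCl and a third holds the product as its acetylide, while the tertiary C–O bond is never broken, so the S centre is retained.

Step 4
Reactants: 5 (S)-dehydrolinalool; 6 2-bromo-4-fluorobenzaldehyde
Product: 7 (S)-2-bromo-4-[(3,7-dimethyloct-6-en-1-yn-3-yl)oxy]benzaldehyde
Conditions: KN(SiMe3)2 (1.0 equiv), THF, −20 °C; then 6, 0 °C → rt
Reagents that add atoms: none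
Why: SNAr (addition–elimination) of the potassium alkoxide of 5 at the C–F carbon para to the formyl group, with fluoride far more labile than the ortho bromide and with retention at the carbinol carbon because only the O–aryl bond is formed.

Step 5
Reactants: 7 (S)-2-bromo-4-[(3,7-dimethyloct-6-en-1-yn-3-yl)oxy]benzaldehyde
Product: 9 2-bromo-4-{[(3S)-5-(3,3-dimethyloxiran-2-yl)-3-methylpent-1-yn-3-yl]oxy}phenyl formate, via epoxy aldehyde 8 (not isolated)
Conditions: mCPBA (2.5 equiv), CH2Cl2, 0 °C → rt
Reagents that add atoms: 3-chloroperoxybenzoic acid O=C(OO)c1cccc(Cl)c1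
Why: Two peracid oxidations in one flask, a fast Prilezhaev epoxidation of the trisubstituted alkene to 8 and then a Baeyer–Villiger oxidation in which the para-alkoxy aryl group migrates in preference to hydrogen, with the terminal alkyne and the aryl bromide inert to mCPBA.

Step 6
Reactants: 9 epoxy formate
Product: 10 (S)-2-bromo-4-[(7-hydroxy-3,7-dimethyloct-1-yn-3-yl)oxy]phenol
Conditions: LiAlH4, Et2O, 0 °C → rt; aqueous work-up
Reagents that add atoms: none
Why: Hydride reduction, in which the formate is cleaved to the phenoxide and the epoxide is opened by SN2 attack at its less substituted carbon, putting the hydroxyl on the tertiary carbon and erasing the epoxide stereocentre, while in ether at or below room temperature the aryl bromide, the undirected alkyne and the now very poor aryloxide leaving group should persist.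

Step 7
Reactants: 10 (S)-2-bromo-4-[(7-hydroxy-3,7-dimethyloct-1-yn-3-yl)oxy]phenol
Product: 11 (S)-6-[3-bromo-4-(tert-butyldimethylsilyloxy)phenoxy]-2,6-dimethyloct-7-yn-2-ol
Conditions: TBSCl, imidazole, CH2Cl2, 0 °C → rt
Reagents that add atoms: tert-butyldimethylsilyl chloride CC(C)(C)[Si](C)(C)Cl
Why: Chemoselective silyl ether formation, since the acidic phenol reacts with TBSCl/imidazole whereas the hindered tertiary alcohol does not.

Step 8
Reactants: 11 TBS ether alcohol
Product: 12 (S)-2-bromo-1-(tert-butyldimethylsilyloxy)-4-{[3,7-dimethyl-7-(triethylsilyloxy)oct-1-yn-3-yl]oxy}benzene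
Conditions: TESOTf, 2,6-lutidine, CH2Cl2, −78 → 0 °C
Reagents that add atoms: triethylsilyl trifluoromethanesulfonate CC[Si](CC)(CC)OS(=O)(=O)C(F)(F)F
Why: Silylation of a tertiary alcohol with a silyl triflate and a hindered base, which removes the last protic nucleophile of the chain without touching the alkyne C–H or the aryl ether.

Step 9
Reactants: 12 (S)-aryl propargyl ether
Product: 13 (S)-7-bromo-6-(tert-butyldimethylsilyloxy)-2-methyl-2-[4-methyl-4-(triethylsilyloxy)pentyl]-2H-chromene
Conditions: Ph3PAuNTf2 (3 mol %), 4 Å MS, CH2Cl2 (0.05 M), rt, dark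
Reagents that add atoms: none
Why: Ph3PAuNTf2, a source of cationic monovalent gold, binds the terminal alkyne as a π-complex, aryl carbon C4a (ortho to O1, para to Br) attacks the terminal alkyne carbon in Friedel–Crafts fashion, and rearomatisation with protodeauration releases 13 and the catalyst; this is the known gold-catalysed intramolecular hydroarylation of aryl propargyl ethers, which includes ethers of tertiary propargylic alcohols. Ring B closes in the 6-endo-dig mode and only the C4–C4a bond is formed. No stereocentre is created, and C2 stays S because the O1–C2 bond is never broken, unlike in the thermal propargyl Claisen route to chromenes, which passes through an achiral ortho-quinone methide. 6-endo should win over 5-exo because the short O1–C2–C3 tether cannot bring internal carbon C3 to the ring without strain, and because the inductive pull of the C2–O bond and the bulk of quaternary C2 offset the usual Markovnikov bias toward C3. Of the two carbons ortho to O1, C4a is open whereas C8 is wedged between O1 and bromine, so closure at C4a should dominate. The chain offers gold no competing π-system or nucleophile (the former 1,6-enyne alkene is now a silylated carbinol and the phenol is capped), and room temperature, sieves and a non-coordinating solvent hold back ionisation of the tertiary propargylic ether and alkyne hydration, while exclusion of light guards 13 against photochemical ring opening.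

Step 10
Reactants: 13 (S)-2H-chromene
Product: 15 (2S,4RS)-7-bromo-6-(tert-butyldimethylsilyloxy)-2-methyl-2-[4-methyl-4-(triethylsilyloxy)pentyl]chroman-4-ol, via C4 hydroperoxide 14 (not isolated)
Conditions: Mn(dpm)3 (10 mol %), PhSiH3, O2 (1 atm), i-PrOH–CH2Cl2, 0 °C; then PPh3
Reagents that add atoms: dioxygen O=O
Why: Mukaiyama hydration by metal-hydride hydrogen-atom transfer, in which hydrogen is delivered to C3 because this gives the benzylic C4 radical, further stabilised by O1 through ring A, which O2 traps as 14 and PPh3 reduces to the alcohol, with C2, the aryl bromide and both silyl ethers untouched and any ketone formed converging in step 11.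

Step 11
Reactants: 15 chroman-4-ol
Product: 16 (S)-7-bromo-6-(tert-butyldimethylsilyloxy)-2-methyl-2-[4-methyl-4-(triethylsilyloxy)pentyl]chroman-4-one
Conditions: Dess–Martin periodinane, CH2Cl2, 0 °C → rt
Reagents that add atoms: none
Why: Dess–Martin oxidation of the benzylic secondary alcohol under non-basic conditions, which removes the C4 stereocentre and avoids enolate-driven retro-oxa-Michael opening of ring B that could scramble C2.

Step 12
Reactants: 16 protected chroman-4-one
Product: 17 (S)-7-bromo-6-hydroxy-2-(4-hydroxy-4-methylpentyl)-2-methylchroman-4-one (target)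
Conditions: Bu4NF, AcOH (1:1), THF, 0 °C → rt
Reagents that add atoms: none
Why: Fluoride-mediated desilylation driven by Si–F bond formation cleaves the aryl TBS ether and the tertiary TES ether in one operation, and the acetic acid buffer keeps the medium too weakly basic for E1cB opening of ring B, so C2 remains S.

**Compound list**

1 | geraniol, (E)-3,7-dimethylocta-2,6-dien-1-ol | CC(C)=CCC/C(C)=C/CO | starting material
2 | (2S,3S)-2,3-epoxygeraniol, [(2S,3S)-3-methyl-3-(4-methylpent-3-enyl)oxiran-2-yl]methanol | OC[C@@H]1O[C@@]1(C)CCC=C(C)C | intermediate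
3 | (2R,3S)-1-chloro-2,3-epoxy-3,7-dimethyloct-6-ene | ClC[C@@H]1O[C@@]1(C)CCC=C(C)C | intermediate
4 | (S)-1-chloro-3,7-dimethylocta-1,6-dien-3-ol, present as its lithium alkoxide, C1=C2 geometry undefined | ClC=C[C@@](C)(O)CCC=C(C)C | intermediate (not isolated)
5 | (S)-3,7-dimethyloct-6-en-1-yn-3-ol, (S)-dehydrolinalool | C#C[C@@](C)(O)CCC=C(C)C | intermediate
6 | 2-bromo-4-fluorobenzaldehyde | O=Cc1ccc(F)cc1Br | starting material
7 | (S)-2-bromo-4-[(3,7-dimethyloct-6-en-1-yn-3-yl)oxy]benzaldehyde | C#C[C@](C)(CCC=C(C)C)Oc1ccc(C=O)c(Br)c1 | intermediate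
8 | 2-bromo-4-{[(3S)-5-(3,3-dimethyloxiran-2-yl)-3-methylpent-1-yn-3-yl]oxy}benzaldehyde, epoxide epimers | C#C[C@](C)(CCC1OC1(C)C)Oc1ccc(C=O)c(Br)c1 | intermediate (not isolated)
9 | 2-bromo-4-{[(3S)-5-(3,3-dimethyloxiran-2-yl)-3-methylpent-1-yn-3-yl]oxy}phenyl formate, epoxide epimers | C#C[C@](C)(CCC1OC1(C)C)Oc1ccc(OC=O)c(Br)c1 | intermediate
10 | (S)-2-bromo-4-[(7-hydroxy-3,7-dimethyloct-1-yn-3-yl)oxy]phenol | C#C[C@](C)(CCCC(C)(C)O)Oc1ccc(O)c(Br)c1 | intermediate
11 | (S)-6-[3-bromo-4-(tert-butyldimethylsilyloxy)phenoxy]-2,6-dimethyloct-7-yn-2-ol | C#C[C@](C)(CCCC(C)(C)O)Oc1ccc(O[Si](C)(C)C(C)(C)C)c(Br)c1 | intermediate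
12 | (S)-2-bromo-1-(tert-butyldimethylsilyloxy)-4-{[3,7-dimethyl-7-(triethylsilyloxy)oct-1-yn-3-yl]oxy}benzene | C#C[C@](C)(CCCC(C)(C)O[Si](CC)(CC)CC)Oc1ccc(O[Si](C)(C)C(C)(C)C)c(Br)c1 | intermediate
13 | (S)-7-bromo-6-(tert-butyldimethylsilyloxy)-2-methyl-2-[4-methyl-4-(triethylsilyloxy)pentyl]-2H-chromene | CC(C)(O[Si](CC)(CC)CC)CCC[C@@]1(C)C=Cc2cc(O[Si](C)(C)C(C)(C)C)c(Br)cc2O1 | intermediate
14 | (2S)-7-bromo-6-(tert-butyldimethylsilyloxy)-4-hydroperoxy-2-methyl-2-[4-methyl-4-(triethylsilyloxy)pentyl]chroman, C4 epimers | CC(C)(O[Si](CC)(CC)CC)CCC[C@@]1(C)CC(OO)c2cc(O[Si](C)(C)C(C)(C)C)c(Br)cc2O1 | intermediate (not isolated)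
15 | (2S,4RS)-7-bromo-6-(tert-butyldimethylsilyloxy)-2-methyl-2-[4-methyl-4-(triethylsilyloxy)pentyl]chroman-4-ol | CC(C)(O[Si](CC)(CC)CC)CCC[C@@]1(C)CC(O)c2cc(O[Si](C)(C)C(C)(C)C)c(Br)cc2O1 | intermediate
16 | (S)-7-bromo-6-(tert-butyldimethylsilyloxy)-2-methyl-2-[4-methyl-4-(triethylsilyloxy)pentyl]chroman-4-one | CC(C)(O[Si](CC)(CC)CC)CCC[C@@]1(C)CC(=O)c2cc(O[Si](C)(C)C(C)(C)C)c(Br)cc2O1 | intermediate
17 | (S)-7-bromo-6-hydroxy-2-(4-hydroxy-4-methylpentyl)-2-methylchroman-4-one | CC(C)(O)CCC[C@@]1(C)CC(=O)c2cc(O)c(Br)cc2O1 | target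

**Step count**

Total step count: 12. Longest linear sequence: 12 steps (1 → 17); 6 enters as a purchased compound in step 4.

**Steps most likely to fail**

Step 9 (key step).
- What may go wrong: the tertiary propargylic O1–C2 bond may ionise under the cationic catalyst or traces of HNTf2, with loss of the aryl group and erosion of enantiopurity.
- Attack may also be slow, because C4a is activated by only one ortho oxygen, and some closure may occur at the hindered ortho carbon.
- Fallback: it sets out from 12 and returns at 16, making the C4–C4a bond by acylation instead of alkyne activation. Dicyclohexylborane adds to the terminal alkyne of 12 to give the (E)-alkenylborane F1. Oxidation with NaBO3·4H2O in buffered aqueous THF gives the β-aryloxy aldehyde F2. Pinnick oxidation (NaClO2, NaH2PO4, 2-methyl-2-butene) gives the carboxylic acid F3. 1-Chloro-N,N,2-trimethylpropenylamine converts it under neutral conditions into the acid chloride F4. SnCl4 with 2,6-di-tert-butylpyridine in CH2Cl2 at −78 °C then closes ring B by intramolecular Friedel–Crafts acylation at C4a. This gives 16 directly, so steps 10 and 11 fall away, and O1–C2 again stays intact.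

Step 4.
- What may go wrong: proton exchange between alkoxide and alkyne may be followed by acetylide addition to the formyl group.
- The tertiary propargylic alkoxide may also fragment by a retro-Favorskii pathway, with loss of material and of enantiopurity, and substitution by the hindered alkoxide may be slow.
- Fallback: it sets out from 5 and returns at 7, replacing the activating group with one that acetylides do not attack readily. The potassium alkoxide of 5 (KN(SiMe3)2, THF) displaces fluoride from commercial 2-bromo-4-fluorobenzonitrile (N#Cc1ccc(F)cc1Br) to give the nitrile F5. iBu2AlH in toluene at −78 °C adds once, mild aqueous acid liberates the aldimine F6, and this hydrolyses in the same work-up to 7.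

Step 10.
- What may go wrong: the benzylic radical may be quenched by a second hydrogen-atom transfer, giving net hydrogenation of C3=C4.
- Hydrogen delivery to C3 next to quaternary C2 may be sluggish, and the products may spread over several oxidation levels.
- Fallback: it sets out from 13 and returns at 15, using ionic instead of radical oxygenation. N-Bromosuccinimide in aqueous DMSO at 0 °C forms the bromonium ion, and water opens it at benzylic C4 to give the trans-bromohydrin F7. Bu3SnH (1.0 equiv) with AIBN in toluene at 80 °C then removes the secondary alkyl bromine, which is abstracted faster than the aryl bromine, to give 15.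

**Further compounds**

F1 | step 9 | dicyclohexyl{(1E,3S)-3-[3-bromo-4-(tert-butyldimethylsilyloxy)phenoxy]-3,7-dimethyl-7-(triethylsilyloxy)oct-1-enyl}borane | C1CCCCC1B(C1CCCCC1)/C=C/[C@](C)(CCCC(C)(C)O[Si](CC)(CC)CC)Oc1ccc(O[Si](C)(C)C(C)(C)C)c(Br)c1
F2 | step 9 | (S)-3-[3-bromo-4-(tert-butyldimethylsilyloxy)phenoxy]-3,7-dimethyl-7-(triethylsilyloxy)octanal | O=CC[C@](C)(CCCC(C)(C)O[Si](CC)(CC)CC)Oc1ccc(O[Si](C)(C)C(C)(C)C)c(Br)c1
F3 | step 9 | (S)-3-[3-bromo-4-(tert-butyldimethylsilyloxy)phenoxy]-3,7-dimethyl-7-(triethylsilyloxy)octanoic acid | OC(=O)C[C@](C)(CCCC(C)(C)O[Si](CC)(CC)CC)Oc1ccc(O[Si](C)(C)C(C)(C)C)c(Br)c1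
F4 | step 9 | (S)-3-[3-bromo-4-(tert-butyldimethylsilyloxy)phenoxy]-3,7-dimethyl-7-(triethylsilyloxy)octanoyl chloride | ClC(=O)C[C@](C)(CCCC(C)(C)O[Si](CC)(CC)CC)Oc1ccc(O[Si](C)(C)C(C)(C)C)c(Br)c1
F5 | step 4 | (S)-2-bromo-4-[(3,7-dimethyloct-6-en-1-yn-3-yl)oxy]benzonitrile | C#C[C@](C)(CCC=C(C)C)Oc1ccc(C#N)c(Br)c1
F6 | step 4 | (S)-2-bromo-4-[(3,7-dimethyloct-6-en-1-yn-3-yl)oxy]benzaldimine | C#C[C@](C)(CCC=C(C)C)Oc1ccc(C=N)c(Br)c1
F7 | step 10 | (2S)-trans-3,7-dibromo-6-(tert-butyldimethylsilyloxy)-2-methyl-2-[4-methyl-4-(triethylsilyloxy)pentyl]chroman-4-ol, both trans isomers | CC(C)(O[Si](CC)(CC)CC)CCC[C@@]1(C)C(Br)C(O)c2cc(O[Si](C)(C)C(C)(C)C)c(Br)cc2O1
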